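## Retrosynthetic overview

1. Target 17 ⇒ tris(benzyl ether) 16 by hydrogenolysis; 16 ⇒ α-benzyloxy lactone 12 + benzylic bromide 14 by enolate C-benzylation at C3 (lactone numbering O1, C2=O, C3, C4, C5). Oxygen is placed on C3 before carbon, so that attack anti to the C4 arylmethyl group gives the trans-3,4-dibenzyl, cis-3-O/4-CH2Ar pattern.
2. 12 ⇒ lactone 9 by enolate hydroxylation and O-benzylation; the C3 configuration of 11 and 12 is erased again in the enolate of step 9.
3. 9 ⇒ open-chain diazoacetate 8: the C3–C4 bond is made by catalyst-controlled carbene insertion into a C4–H bond. This closes the γ-lactone, the only ring formed in the route (both benzene rings are bought), and sets C4.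
4. Enabling feature: C4 is a plain CH2 whose two enantiotopic C–H bonds lie 1,5 to the carbene carbon (future C3) across C2, O1 and C5, so a five-membered transition state reaches it. Its neighbours C5 (O–CH2) and the benzylic CH2 would need four- and six-membered closures.
5. 8 ⇒ 4-allyl-2,6-dimethoxyphenol 1 by benzylation, hydroboration–oxidation, bromoacetylation and diazo formation.

Key step: step 5

Remark: 1, 13 and all reagents are taken as commercial, and Rh2(4R-MPPIM)4 is taken as the catalyst enantiomer that gives (R)-9; if the sense proves opposite, Rh2(4S-MPPIM)4 is used and nothing else changes.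

## Route

Step 1
Reactants: 1 4-allyl-2,6-dimethoxyphenol
Product: 2 5-allyl-2-(benzyloxy)-1,3-dimethoxybenzene
Conditions: BnBr, K2CO3, DMF, 60 °C
Reagents that add atoms: benzyl bromide, BrCc1ccccc1
Why: Williamson ether synthesis on the phenoxide should mask the phenol, which would otherwise quench the carbene of step 5 and the enolates of steps 6 and 9; no stereocenter is involved.

Step 2
Reactants: 2 5-allyl-2-(benzyloxy)-1,3-dimethoxybenzene
Product: 4 3-[4-(benzyloxy)-3,5-dimethoxyphenyl]propan-1-ol, via B-alkyl-9-BBN adduct 3 (not isolated)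
Conditions: 9-BBN, THF, 0 °C to rt; then NaOH, H2O2, H2O, 0 °C to rt
Reagents that add atoms: hydrogen peroxide, OO (gives the hydroxyl oxygen of 4); 9-borabicyclo[3.3.1]nonane, [BH]1C2CCCC1CCC2 (its boron and carbon atoms stay only in 3)
Why: Anti-Markovnikov hydroboration–oxidation of the terminal alkene with a bulky borane should give the primary alcohol; the aryl benzyl ether is inert and no stereocenter is formed.

Step 3
Reactants: 4 3-[4-(benzyloxy)-3,5-dimethoxyphenyl]propan-1-ol
Product: 5 3-[4-(benzyloxy)-3,5-dimethoxyphenyl]propyl 2-bromoacetate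
Conditions: BrCH2COBr, NaHCO3, MeCN, 0 °C
Reagents that add atoms: bromoacetyl bromide, BrCC(Br)=O
Why: Acylation of a primary alcohol by an acid bromide under mild buffering should be clean and brings in C2 and C3 of the lactone.

Step 4
Reactants: 5 3-[4-(benzyloxy)-3,5-dimethoxyphenyl]propyl 2-bromoacetate
Product: 8 3-[4-(benzyloxy)-3,5-dimethoxyphenyl]propyl 2-diazoacetate, via N-alkylated ditosylhydrazine 6 (not isolated), via glyoxylate tosylhydrazone 7 (not isolated)
Conditions: TsNHNHTs, DBU, THF, 0 °C
Reagents that add atoms: N,N'-ditosylhydrazine, Cc1ccc(cc1)S(=O)(=O)NNS(=O)(=O)c1ccc(C)cc1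
Why: N-alkylation of the ditosylhydrazine by the bromoacetate followed by two base-induced sulfinate eliminations (Bamford–Stevens type) is an established way from bromoacetates to diazoacetates and touches nothing else in 5.

Step 5
Reactants: 8 3-[4-(benzyloxy)-3,5-dimethoxyphenyl]propyl 2-diazoacetate
Product: 9 (R)-4-[4-(benzyloxy)-3,5-dimethoxybenzyl]dihydrofuran-2(3H)-one
Conditions: Rh2(4R-MPPIM)4 (1 mol %), CH2Cl2, reflux, slow addition of 8
Reagents that add atoms: none
Why: The carboxamidate complex of divalent rhodium, dirhodium tetrakis[methyl (4R)-2-oxo-1-(3-phenylpropanoyl)imidazolidine-4-carboxylate], should expel N2 from 8 to give an electrophilic rhodium carbene at the future C3, which inserts into a C4–H bond through a concerted, asynchronous three-centre transition state (hydride shift toward the carbene carbon with C3–C4 bond formation). The closest known reaction type is the enantioselective intramolecular C–H insertion of primary-alkyl diazoacetates under chiral dirhodium carboxamidate catalysis, which is established for 3-arylpropyl diazoacetates giving 4-benzyl-γ-butyrolactones. The lactone closes in the 1,5-insertion mode: the carbene carbon reaches the σ C–H bond of C4 through a five-membered cyclic transition state that contains C2, O1 and C5. The new stereocenter C4 is set by the catalyst alone, whose chiral ligand pocket selects one of the two enantiotopic hydrogens of the C4 methylene; the (R) configuration is expected. The step needs site selectivity for C4–H over the C5–H bonds (β-lactone) and the benzylic C–H bonds (δ-lactone), and suppression of carbene dimerization. The weakly electrophilic carboxamidate carbene with its preference for five-membered closure, the slow addition, and the benzyl ether on the phenol (no O–H insertion) should secure this.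

Step 6
Reactants: 9 (R)-4-[4-(benzyloxy)-3,5-dimethoxybenzyl]dihydrofuran-2(3H)-one
Product: 11 (3R,4S)-4-[4-(benzyloxy)-3,5-dimethoxybenzyl]-3-hydroxydihydrofuran-2(3H)-one, via potassium enolate 10 (not isolated)
Conditions: KN(SiMe3)2, THF, −78 °C; then 3-phenyl-2-(phenylsulfonyl)oxaziridine, −78 °C; AcOH quench
Reagents that add atoms: 3-phenyl-2-(phenylsulfonyl)oxaziridine, O=S(=O)(c1ccccc1)N1OC1c1ccccc1
Why: Electrophilic enolate hydroxylation with an N-sulfonyloxaziridine (Davis oxidation) should deliver oxygen to C3 mainly anti to the C4 substituent (trans product); either C3 epimer serves, because C3 becomes planar again in step 9.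

Step 7
Reactants: 11 (3R,4S)-4-[4-(benzyloxy)-3,5-dimethoxybenzyl]-3-hydroxydihydrofuran-2(3H)-one
Product: 12 (3R,4S)-3-(benzyloxy)-4-[4-(benzyloxy)-3,5-dimethoxybenzyl]dihydrofuran-2(3H)-one
Conditions: BnBr, Ag2O, CH2Cl2, rt, dark
Reagents that add atoms: benzyl bromide, BrCc1ccccc1
Why: Silver-oxide-promoted O-benzylation of an α-hydroxy ester runs under neutral conditions that should leave the lactone closed, and gives an ether that survives the enolate chemistry and falls off in the final hydrogenolysis.

Step 8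
Reactants: 13 [4-(benzyloxy)-3-methoxyphenyl]methanol
Product: 14 1-(benzyloxy)-4-(bromomethyl)-2-methoxybenzene
Conditions: PBr3, Et2O, 0 °C
Reagents that add atoms: phosphorus tribromide, BrP(Br)Br
Why: Conversion of an electron-rich benzylic alcohol into the bromide with PBr3 is routine; the bromide is used at once in step 9.

Step 9
Reactants: 12 (3R,4S)-3-(benzyloxy)-4-[4-(benzyloxy)-3,5-dimethoxybenzyl]dihydrofuran-2(3H)-one; 14 1-(benzyloxy)-4-(bromomethyl)-2-methoxybenzene
Product: 16 (3S,4S)-3-(benzyloxy)-3-[4-(benzyloxy)-3-methoxybenzyl]-4-[4-(benzyloxy)-3,5-dimethoxybenzyl]dihydrofuran-2(3H)-one, via lithium enolate 15 (not isolated)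
Conditions: LiN(iPr)2, THF, −78 °C; then 14, DMPU, −78 to −40 °C
Reagents that add atoms: none
Why: Alkylation of the planar α-alkoxy lactone enolate by the reactive benzylic bromide should occur on the face opposite the C4 arylmethyl group (1,2-induction), so the new benzyl group ends trans to it and the C3 oxygen cis, which sets the quaternary C3 stereocenter as (S).

Step 10
Reactants: 16 (3S,4S)-3-(benzyloxy)-3-[4-(benzyloxy)-3-methoxybenzyl]-4-[4-(benzyloxy)-3,5-dimethoxybenzyl]dihydrofuran-2(3H)-one
Product: 17 (3S,4S)-3-hydroxy-3-(4-hydroxy-3-methoxybenzyl)-4-(4-hydroxy-3,5-dimethoxybenzyl)dihydrofuran-2(3H)-one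
Conditions: H2 (1 atm), Pd(OH)2/C, EtOAc–MeOH, rt
Reagents that add atoms: none
Why: Palladium-catalysed hydrogenolysis should cleave the two aryl benzyl ethers and the tertiary alkyl benzyl ether; the molecule holds no other reducible group and neither stereocenter is touched.

## Compound list

1 | 4-allyl-2,6-dimethoxyphenol | C=CCc1cc(OC)c(O)c(OC)c1 | starting material
2 | 5-allyl-2-(benzyloxy)-1,3-dimethoxybenzene | C=CCc1cc(OC)c(OCc2ccccc2)c(OC)c1 | intermediate
3 | 9-{3-[4-(benzyloxy)-3,5-dimethoxyphenyl]propyl}-9-borabicyclo[3.3.1]nonane | COc1cc(CCCB2C3CCCC2CCC3)cc(OC)c1OCc1ccccc1 | intermediate (not isolated)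
4 | 3-[4-(benzyloxy)-3,5-dimethoxyphenyl]propan-1-ol | OCCCc1cc(OC)c(OCc2ccccc2)c(OC)c1 | intermediate
5 | 3-[4-(benzyloxy)-3,5-dimethoxyphenyl]propyl 2-bromoacetate | BrCC(=O)OCCCc1cc(OC)c(OCc2ccccc2)c(OC)c1 | intermediate
6 | 3-[4-(benzyloxy)-3,5-dimethoxyphenyl]propyl 2-[1,2-bis(4-methylphenylsulfonyl)hydrazinyl]acetate | Cc1ccc(cc1)S(=O)(=O)NN(CC(=O)OCCCc1cc(OC)c(OCc2ccccc2)c(OC)c1)S(=O)(=O)c1ccc(C)cc1 | intermediate (not isolated)
7 | 3-[4-(benzyloxy)-3,5-dimethoxyphenyl]propyl 2-[2-(4-methylphenylsulfonyl)hydrazinylidene]acetate | Cc1ccc(cc1)S(=O)(=O)NN=CC(=O)OCCCc1cc(OC)c(OCc2ccccc2)c(OC)c1 | intermediate (not isolated)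
8 | 3-[4-(benzyloxy)-3,5-dimethoxyphenyl]propyl 2-diazoacetate | [N-]=[N+]=CC(=O)OCCCc1cc(OC)c(OCc2ccccc2)c(OC)c1 | intermediate
9 | (R)-4-[4-(benzyloxy)-3,5-dimethoxybenzyl]dihydrofuran-2(3H)-one | O=C1C[C@@H](Cc2cc(OC)c(OCc3ccccc3)c(OC)c2)CO1 | intermediate
10 | potassium enolate of 9 (potassium 4-[4-(benzyloxy)-3,5-dimethoxybenzyl]-4,5-dihydrofuran-2-olate, C4 as in 9) | [K+].[O-]C1=C[C@@H](Cc2cc(OC)c(OCc3ccccc3)c(OC)c2)CO1 | intermediate (not isolated)
11 | (3R,4S)-4-[4-(benzyloxy)-3,5-dimethoxybenzyl]-3-hydroxydihydrofuran-2(3H)-one (3-OH trans to the 4-arylmethyl group) | O=C1[C@H](O)[C@@H](Cc2cc(OC)c(OCc3ccccc3)c(OC)c2)CO1 | intermediate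
12 | (3R,4S)-3-(benzyloxy)-4-[4-(benzyloxy)-3,5-dimethoxybenzyl]dihydrofuran-2(3H)-one | O=C1[C@H](OCc2ccccc2)[C@@H](Cc2cc(OC)c(OCc3ccccc3)c(OC)c2)CO1 | intermediate
13 | [4-(benzyloxy)-3-methoxyphenyl]methanol | COc1cc(CO)ccc1OCc1ccccc1 | starting material
14 | 1-(benzyloxy)-4-(bromomethyl)-2-methoxybenzene | COc1cc(CBr)ccc1OCc1ccccc1 | intermediate
15 | lithium enolate of 12 (lithium 3-(benzyloxy)-4-[4-(benzyloxy)-3,5-dimethoxybenzyl]-4,5-dihydrofuran-2-olate, C4 as in 12) | [Li+].[O-]C1=C(OCc2ccccc2)[C@@H](Cc2cc(OC)c(OCc3ccccc3)c(OC)c2)CO1 | intermediate (not isolated)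
16 | (3S,4S)-3-(benzyloxy)-3-[4-(benzyloxy)-3-methoxybenzyl]-4-[4-(benzyloxy)-3,5-dimethoxybenzyl]dihydrofuran-2(3H)-one | COc1cc(C[C@@]2(OCc3ccccc3)C(=O)OC[C@@H]2Cc2cc(OC)c(OCc3ccccc3)c(OC)c2)ccc1OCc1ccccc1 | intermediate
17 | (3S,4S)-3-hydroxy-3-(4-hydroxy-3-methoxybenzyl)-4-(4-hydroxy-3,5-dimethoxybenzyl)dihydrofuran-2(3H)-one | COc1cc(C[C@@]2(O)C(=O)OC[C@@H]2Cc2cc(OC)c(O)c(OC)c2)ccc1O | target

## Step count and risks

Total steps: 10. Longest linear sequence: 9 (steps 1–7, 9 and 10; step 8 is a one-step side branch).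

Steps most likely to fail:

**Step 5.** The carbene may insert at the wrong C–H bond (O–CH2 or benzylic), dimerize, or discriminate poorly between the two C4 hydrogens, which would erode the enantiomeric purity of everything downstream. The fallback sets out from 4 and returns at 9, using auxiliary-controlled alkylation instead of C–H insertion. Alcohol 4 is oxidized (TEMPO, PhI(OAc)2, MeCN–H2O) to 3-[4-(benzyloxy)-3,5-dimethoxyphenyl]propanoic acid F1. Its pivaloyl mixed anhydride is coupled with (S)-4-benzyloxazolidin-2-one (Et3N, LiCl, THF) to give imide (S)-4-benzyl-3-{3-[4-(benzyloxy)-3,5-dimethoxyphenyl]propanoyl}oxazolidin-2-one F2. Its sodium enolate (NaN(SiMe3)2, THF, −78 °C) is alkylated with tert-butyl bromoacetate on the face away from the auxiliary benzyl group to give tert-butyl (R)-3-[(S)-4-benzyl-2-oxooxazolidine-3-carbonyl]-4-[4-(benzyloxy)-3,5-dimethoxyphenyl]butanoate F3. LiBH4 (Et2O, MeOH, 0 °C) removes the auxiliary reductively to give tert-butyl (R)-4-[4-(benzyloxy)-3,5-dimethoxyphenyl]-3-(hydroxymethyl)butanoate F4, and CF3CO2H in CH2Cl2 closes the lactone to 9.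

**Step 9.** The hindered, fully substituted enolate may react sluggishly, alkylate on oxygen, lose facial selectivity, or outlive the labile bromide 14. The fallback sets out from 12 and returns at 17. The same lithium enolate 15 is added at −78 °C to commercial 4-(benzyloxy)-3-methoxybenzaldehyde, a smaller and more reactive electrophile that should approach from the same face. This aldol addition gives (3R,4S)-3-(benzyloxy)-3-{[4-(benzyloxy)-3-methoxyphenyl](hydroxy)methyl}-4-[4-(benzyloxy)-3,5-dimethoxybenzyl]dihydrofuran-2(3H)-one F5; the spatial arrangement at C3 is that of 16, the descriptor changes only through ligand priorities, and the carbinol configuration is of no consequence. Hydrogenolysis (H2, Pd/C, AcOH, trace HClO4) then removes the benzylic hydroxyl group and all three benzyl ethers in one operation to give 17.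

**Step 10.** Hydrogenolysis of the crowded tertiary benzyl ether at C3 may stall after the two aryl ethers have been cleaved. The fallback sets out from 16 and returns at 17: Lewis-acid debenzylation with BCl3 and pentamethylbenzene as cation scavenger (CH2Cl2, −78 °C), which should cleave all three benzyl ethers without touching the methyl ethers or the lactone (no new compound, F0).

## Further compounds

F1 | step 5 | 3-[4-(benzyloxy)-3,5-dimethoxyphenyl]propanoic acid | OC(=O)CCc1cc(OC)c(OCc2ccccc2)c(OC)c1
F2 | step 5 | (S)-4-benzyl-3-{3-[4-(benzyloxy)-3,5-dimethoxyphenyl]propanoyl}oxazolidin-2-one | O=C(CCc1cc(OC)c(OCc2ccccc2)c(OC)c1)N1C(=O)OC[C@@H]1Cc1ccccc1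
F3 | step 5 | tert-butyl (R)-3-[(S)-4-benzyl-2-oxooxazolidine-3-carbonyl]-4-[4-(benzyloxy)-3,5-dimethoxyphenyl]butanoate | CC(C)(C)OC(=O)C[C@@H](Cc1cc(OC)c(OCc2ccccc2)c(OC)c1)C(=O)N1C(=O)OC[C@@H]1Cc1ccccc1
F4 | step 5 | tert-butyl (R)-4-[4-(benzyloxy)-3,5-dimethoxyphenyl]-3-(hydroxymethyl)butanoate | CC(C)(C)OC(=O)C[C@@H](Cc1cc(OC)c(OCc2ccccc2)c(OC)c1)CO
F5 | step 9 | (3R,4S)-3-(benzyloxy)-3-{[4-(benzyloxy)-3-methoxyphenyl](hydroxy)methyl}-4-[4-(benzyloxy)-3,5-dimethoxybenzyl]dihydrofuran-2(3H)-one, carbinol carbon unassigned | COc1cc(C(O)[C@@]2(OCc3ccccc3)C(=O)OC[C@@H]2Cc2cc(OC)c(OCc3ccccc3)c(OC)c2)ccc1OCc1ccccc1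
F0 | step 10 | none | none
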